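**Plan**
1. Carotenoid numbering is used: ring C1–C6 (C1 = CMe2, C3 and C4 = carbinols, C5=C6), chain C7–C15 and C15'–C7', open ψ-end C6'–C1'.
2. Retrosynthetic cuts, in order: the two O–Si bonds; C6–C7 (C9 ring enol triflate + complete C31 undecaenyl boronate); C7=C8 (one-carbon boron-Wittig on the C30 aldehyde); C7'=C8' (Wittig, geranyl C10 + crocetin dialdehyde C20).
3. Forward: the cyclohexene ring is not built but taken from ketoisophorone and elaborated in six steps; the chain grows C10 + C20 → C30 → C31; the last C–C bond joins ring and chain, then desilylation.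
4. The union is placed at the most hindered bond. C6 is a fully substituted sp2 carbon between quaternary C1 and methyl-bearing C5. Because C1 is quaternary, a C6 ketone can enolise only toward C5, so the enol triflate fixes the C5=C6 bond and makes C6 a coupling site; the C3/C4 diol is remote from C6 and is finished beforehand.
5. Stereochemistry: C3 from asymmetric transfer hydrogenation of ketoisophorone; C4 relayed from C3 (epoxidation anti to the C3 silyloxy group, C4–O bond kept in the reductive opening); 5'E and the inner chain E bonds from geranyl bromide and crocetin dialdehyde; 7'E by iodine equilibration; 7E from the boron-Wittig step.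

Key step: step 10

Remark: ketoisophorone, (E)-geranyl bromide and all-E crocetin dialdehyde are taken as commercial materials; all polyene steps are run degassed and with exclusion of light. TBS = tert-butyldimethylsilyl, Bpin = pinacolatoboryl.

**Step 1**
Reactants: 1 ketoisophorone (2,6,6-trimethylcyclohex-2-ene-1,4-dione)
Product: 2 (4R)-4-hydroxy-2,6,6-trimethylcyclohex-2-en-1-one
Conditions: RuCl[(R,R)-TsDPEN](p-cymene) (1 mol%), KOH (cat.), iPrOH, rt
Reagents that add atoms: none
Why: Asymmetric transfer hydrogenation (Noyori type) should reduce only the C4 carbonyl, which lies between a CH2 and a CH= group, and leave the C1 carbonyl shielded by the gem-dimethyl and 2-methyl groups; with the enone π bond in the role of the aryl group of the aryl-ketone model, the R,R catalyst should give the 4R carbinol, the future C3 of the target.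

**Step 2**
Reactants: 2 (4R)-4-hydroxy-2,6,6-trimethylcyclohex-2-en-1-one
Product: 3 (4R)-4-(TBS-oxy)-2,6,6-trimethylcyclohex-2-en-1-one
Conditions: TBSCl, imidazole, DMF, rt
Reagents that add atoms: tert-butyldimethylsilyl chloride, CC(C)(C)[Si](C)(C)Cl
Why: Standard imidazole-mediated O-silylation of a secondary alcohol, which also removes the syn-directing free hydroxyl before the epoxidation.

**Step 3**
Reactants: 3 (4R)-4-(TBS-oxy)-2,6,6-trimethylcyclohex-2-en-1-one
Product: 4 (1S,5R,6S)-5-(TBS-oxy)-1,3,3-trimethyl-7-oxabicyclo[4.1.0]heptan-2-one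
Conditions: 30% aq. H2O2, NaOH (cat.), MeOH, 0 °C
Reagents that add atoms: hydrogen peroxide, OO
Why: Weitz–Scheffer epoxidation, in which hydroperoxide should add to the enone β-carbon from the face opposite the bulky silyloxy group and the enolate closes on oxygen on that same face, so the oxirane oxygen at the future C4 stands trans to the silyloxy oxygen at the future C3.

**Step 4**
Reactants: 4 (1S,5R,6S)-5-(TBS-oxy)-1,3,3-trimethyl-7-oxabicyclo[4.1.0]heptan-2-one
Product: 5 (3R,4R)-4-(TBS-oxy)-3-hydroxy-2,6,6-trimethylcyclohexan-1-one (C2 epimer mixture)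
Conditions: SmI2 (2.5 equiv), THF/MeOH, −90 °C
Reagents that add atoms: none
Why: SmI2 reduction of an α,β-epoxy ketone, in which the ketyl expels the α-oxygen and methanol protonates the samarium enolate at low temperature before β-elimination, while the β C–O bond (future C4–O) is not touched and keeps its configuration; the C2 epimers are erased in step 6.

**Step 5**
Reactants: 5 (3R,4R)-4-(TBS-oxy)-3-hydroxy-2,6,6-trimethylcyclohexan-1-one
Product: 6 (3R,4R)-3,4-bis(TBS-oxy)-2,6,6-trimethylcyclohexan-1-one (C2 epimer mixture)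
Conditions: TBSOTf, 2,6-lutidine, CH2Cl2, −78 → 0 °C
Reagents that add atoms: tert-butyldimethylsilyl triflate, CC(C)(C)[Si](C)(C)OS(=O)(=O)C(F)(F)F
Why: Silyl triflate with a hindered pyridine base should silylate the hindered secondary alcohol at low temperature without enolising the β-hydroxy ketone, and a 1,2-silyl shift would be without consequence because both oxygens end as TBS ethers.

**Step 6**
Reactants: 6 (3R,4R)-3,4-bis(TBS-oxy)-2,6,6-trimethylcyclohexan-1-one
Product: 8 (3R,4R)-3,4-bis(TBS-oxy)-2,6,6-trimethylcyclohex-1-en-1-yl triflate, via lithium enolate 7 (not isolated)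
Conditions: LDA, THF, −78 °C; PhNTf2, −78 → 0 °C
Reagents that add atoms: N-phenyl-bis(trifluoromethanesulfonimide), O=S(=O)(N(c1ccccc1)S(=O)(=O)C(F)(F)F)C(F)(F)F
Why: Kinetic enolisation and O-triflation, in which LDA can remove only the C2 hydrogen because C6 is quaternary, so a single enolate regioisomer forms and is trapped on oxygen; the lithium counter-ion and low temperature are chosen to hold back E1cB loss of the β-silyloxy group, and the C2 stereocentre disappears.

**Step 7**
Reactants: 9 geranyl bromide
Product: 10 geranyltriphenylphosphonium bromide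
Conditions: PPh3, toluene, rt, dark
Reagents that add atoms: triphenylphosphine, c1ccc(cc1)P(c1ccccc1)c1ccccc1
Why: SN2 quaternisation of a primary allylic bromide by triphenylphosphine at room temperature, which leaves the 2E double bond untouched.

**Step 8**
Reactants: 10 geranyltriphenylphosphonium bromide; 11 crocetin dialdehyde (2 equiv)
Product: 14 apo-8'-lycopenal (all-E C30 aldehyde), via geranylidenetriphenylphosphorane 12 (not isolated), via 16Z aldehyde 13 (not isolated)
Conditions: NaHMDS, THF, −78 → 0 °C; add to 11, THF/CH2Cl2, −40 °C → rt; then I2 (cat.), CH2Cl2, visible light, rt; crystallisation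
Reagents that add atoms: none
Why: Wittig reaction in which the allylic ylide adds to one formyl group of the dialdehyde used in excess (the mono-adduct is the less electrophilic aldehyde); the new C16=C17 bond (C8'=C7' of the target) forms as an E/Z mixture, and iodine-catalysed photo-equilibration should convert the strained 16Z isomer into the all-E aldehyde.

**Step 9**
Reactants: 14 apo-8'-lycopenal
Product: 15 all-E C31 undecaenyl pinacol boronate
Conditions: CH2(Bpin)2, LiTMP, THF, 0 °C; then 14, −78 °C → rt
Reagents that add atoms: bis(pinacolatoboryl)methane, CC1(C)OB(CB2OC(C)(C)C(C)(C)O2)OC1(C)C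
Why: Boron-Wittig olefination, in which the lithiated geminal diboronate adds 1,2 to the aldehyde and the resulting oxaboretanide undergoes syn B–O elimination from the arrangement with the polyenyl chain anti to the remaining Bpin group, so the new C7=C8 bond should be E.

**Step 10**
Reactants: 8 (3R,4R)-3,4-bis(TBS-oxy)-2,6,6-trimethylcyclohex-1-en-1-yl triflate; 15 all-E C31 undecaenyl pinacol boronate
Product: 16 (3R,4R)-3,4-bis(TBS-oxy)-β,ψ-carotene
Conditions: Pd(OAc)2 (5 mol%), SPhos (10 mol%), K3PO4, THF/H2O, 40 °C, degassed, dark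
Reagents that add atoms: none
Why: Suzuki–Miyaura coupling: Pd(0)/SPhos inserts into the C6–O bond of enol triflate 8, phosphate and water activate alkenylboronate 15 for transmetalation, and reductive elimination forms the C6–C7 sp2–sp2 bond with retention at both alkenes, so the 7E geometry comes from 15 and the C5=C6 position from 8. The closest known reaction type is the Pd-catalysed coupling of 2,6,6-trimethylcyclohexenyl triflates with polyenyl organometallics at this same position of retinoids. No ring is closed and no stereocentre is formed; C3 and C4 are spectators held as silyl ethers, which also keep the allylic C4–O bond from ionising. The step needs cross-coupling to outrun protodeboronation of 15 and S–O cleavage of 8, and it must leave the all-E undecaene intact. The bulky electron-rich biarylphosphine should give fast oxidative addition and reductive elimination at the carbon flanked by quaternary C1 and the C5 methyl group, and the mild temperature with exclusion of light and oxygen protects the polyene. Because C1 is quaternary there is no regioisomeric triflate and hence no regioisomeric diene.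

**Step 11**
Reactants: 16 (3R,4R)-3,4-bis(TBS-oxy)-β,ψ-carotene
Product: 17 (3R,4R)-β,ψ-carotene-3,4-diol
Conditions: TBAF, THF, rt, dark
Reagents that add atoms: none
Why: Fluoride-induced Si–O cleavage driven by the Si–F bond, whose basic medium avoids ionisation of the allylic C4–O bond, so both carbinol centres keep their configuration and the polyene is not touched.

**Compound list**
1 | 2,6,6-trimethylcyclohex-2-ene-1,4-dione (ketoisophorone) | CC1=CC(=O)CC(C)(C)C1=O | starting material
2 | (4R)-4-hydroxy-2,6,6-trimethylcyclohex-2-en-1-one | O=C1C(C)=C[C@H](O)CC1(C)C | intermediate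
3 | (4R)-4-[(tert-butyldimethylsilyl)oxy]-2,6,6-trimethylcyclohex-2-en-1-one | O=C1C(C)=C[C@H](O[Si](C)(C)C(C)(C)C)CC1(C)C | intermediate
4 | (1S,5R,6S)-5-[(tert-butyldimethylsilyl)oxy]-1,3,3-trimethyl-7-oxabicyclo[4.1.0]heptan-2-one (oxirane trans to the silyloxy group) | O=C1[C@@]2(C)O[C@H]2[C@H](O[Si](C)(C)C(C)(C)C)CC1(C)C | intermediate
5 | (3R,4R)-4-[(tert-butyldimethylsilyl)oxy]-3-hydroxy-2,6,6-trimethylcyclohexan-1-one (C2 epimer mixture, trans-3,4) | O=C1C(C)[C@@H](O)[C@H](O[Si](C)(C)C(C)(C)C)CC1(C)C | intermediate
6 | (3R,4R)-3,4-bis[(tert-butyldimethylsilyl)oxy]-2,6,6-trimethylcyclohexan-1-one (C2 epimer mixture) | O=C1C(C)[C@@H](O[Si](C)(C)C(C)(C)C)[C@H](O[Si](C)(C)C(C)(C)C)CC1(C)C | intermediate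
7 | lithium (3R,4R)-3,4-bis[(tert-butyldimethylsilyl)oxy]-2,6,6-trimethylcyclohex-1-en-1-olate | [Li]OC1=C(C)[C@@H](O[Si](C)(C)C(C)(C)C)[C@H](O[Si](C)(C)C(C)(C)C)CC1(C)C | intermediate (not isolated)
8 | (3R,4R)-3,4-bis[(tert-butyldimethylsilyl)oxy]-2,6,6-trimethylcyclohex-1-en-1-yl trifluoromethanesulfonate | O=S(=O)(OC1=C(C)[C@@H](O[Si](C)(C)C(C)(C)C)[C@H](O[Si](C)(C)C(C)(C)C)CC1(C)C)C(F)(F)F | intermediate
9 | geranyl bromide, (2E)-1-bromo-3,7-dimethylocta-2,6-diene | CC(C)=CCC/C(C)=C/CBr | starting material
10 | [(2E)-3,7-dimethylocta-2,6-dien-1-yl]triphenylphosphonium bromide | CC(C)=CCC/C(C)=C/C[P+](c1ccccc1)(c1ccccc1)c1ccccc1.[Br-] | intermediate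
11 | crocetin dialdehyde, (2E,4E,6E,8E,10E,12E,14E)-2,6,11,15-tetramethylhexadeca-2,4,6,8,10,12,14-heptaenedial | O=C/C(C)=C/C=C/C(C)=C/C=C/C=C(C)/C=C/C=C(C)/C=O | starting material
12 | [(2E)-3,7-dimethylocta-2,6-dien-1-ylidene]triphenylphosphorane | CC(C)=CCC/C(C)=C/C=P(c1ccccc1)(c1ccccc1)c1ccccc1 | intermediate (not isolated)
13 | (2E,4E,6E,8E,10E,12E,14E,16Z,18E)-2,6,11,15,19,23-hexamethyltetracosa-2,4,6,8,10,12,14,16,18,22-decaenal | CC(C)=CCC/C(C)=C/C=C\C(C)=C\C=C\C(C)=C\C=C\C=C(C)\C=C\C=C(C)\C=O | intermediate (not isolated)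
14 | (2E,4E,6E,8E,10E,12E,14E,16E,18E)-2,6,11,15,19,23-hexamethyltetracosa-2,4,6,8,10,12,14,16,18,22-decaenal (apo-8'-lycopenal) | CC(C)=CCC/C(C)=C/C=C/C(C)=C/C=C/C(C)=C/C=C/C=C(C)/C=C/C=C(C)/C=O | intermediate
15 | 2-[(1E,3E,5E,7E,9E,11E,13E,15E,17E,19E)-3,7,12,16,20,24-hexamethylpentacosa-1,3,5,7,9,11,13,15,17,19,23-undecaen-1-yl]-4,4,5,5-tetramethyl-1,3,2-dioxaborolane | CC(C)=CCC/C(C)=C/C=C/C(C)=C/C=C/C(C)=C/C=C/C=C(C)/C=C/C=C(C)/C=C/B1OC(C)(C)C(C)(C)O1 | intermediate
16 | (3R,4R)-3,4-bis[(tert-butyldimethylsilyl)oxy]-β,ψ-carotene (all-E) | CC(C)=CCC/C(C)=C/C=C/C(C)=C/C=C/C(C)=C/C=C/C=C(C)/C=C/C=C(C)/C=C/C1=C(C)[C@@H](O[Si](C)(C)C(C)(C)C)[C@H](O[Si](C)(C)C(C)(C)C)CC1(C)C | intermediate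
17 | (3R,4R)-β,ψ-carotene-3,4-diol (all-E, trans-diol) | CC(C)=CCC/C(C)=C/C=C/C(C)=C/C=C/C(C)=C/C=C/C=C(C)/C=C/C=C(C)/C=C/C1=C(C)[C@@H](O)[C@H](O)CC1(C)C | target

**Step count and risks**
Total: 11 steps. Longest linear sequence: 8 steps (steps 1–6, 10, 11).

Most likely to fail, in order of risk:

Step 10. Oxidative addition and transmetalation at the hindered C6 centre may be slow, so that protodeboronation of the polyenyl boronate, hydrolytic S–O cleavage of the triflate and E/Z scrambling win. The fallback reverses the polarity so that the hindered partner becomes the nucleophile and oxidative addition takes place at an unhindered polyenyl iodide. It sets out from 8 and 14. Triflate 8 is borylated (B2pin2, PdCl2(PPh3)2, PPh3, KOPh, toluene, 50–80 °C; the slow insertion is paid for on the robust C9 fragment) to the ring pinacol boronate F1. Aldehyde 14 is converted by Takai iodo-olefination (CHI3, CrCl2, THF, 0 °C → rt) into the C31 (E)-alkenyl iodide F2. F1 and F2 are joined by thallium-accelerated Suzuki coupling (Pd(PPh3)4, TlOEt, THF/H2O, rt), which comes back to the route at 16.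

Step 6. The enolate may lose silanolate by β-elimination (E1cB), or deprotonation of the hindered tertiary α-C–H may stay incomplete. The fallback avoids enolate chemistry. It sets out from 6, which is condensed with hydrazine (N2H4·H2O, Et3N, EtOH, 80 °C) to the hydrazone F3. Barton iodination (I2, tetramethylguanidine, THF, 0 °C → rt) should give the vinyl iodide F4, the quaternary C1 again forcing the double bond toward C5. F4 is coupled with 15 under the conditions of step 10 and the route is rejoined at 16.

Step 9. The boron-stabilised carbanion may add in a conjugate sense along the extended polyenal, or the elimination may not be fully E-selective. The fallback brings in C7 as an alkyne. It sets out from 14, which is homologated by the Colvin rearrangement (TMSCHN2, LDA, THF, −78 °C → rt) to the terminal C31 enyne F5. Zirconium-catalysed hydroboration (pinacolborane, Cp2Zr(H)Cl cat., Et3N, CH2Cl2, rt), a syn addition with boron at the terminal carbon, should give the E boronate and comes back to the route at 15.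

**Further compounds**
F1 | step 10 | 2-{(3R,4R)-3,4-bis[(tert-butyldimethylsilyl)oxy]-2,6,6-trimethylcyclohex-1-en-1-yl}-4,4,5,5-tetramethyl-1,3,2-dioxaborolane | CC1(C)OB(OC1(C)C)C1=C(C)[C@@H](O[Si](C)(C)C(C)(C)C)[C@H](O[Si](C)(C)C(C)(C)C)CC1(C)C
F2 | step 10 | (1E,3E,5E,7E,9E,11E,13E,15E,17E,19E)-1-iodo-3,7,12,16,20,24-hexamethylpentacosa-1,3,5,7,9,11,13,15,17,19,23-undecaene | CC(C)=CCC/C(C)=C/C=C/C(C)=C/C=C/C(C)=C/C=C/C=C(C)/C=C/C=C(C)/C=C/I
F3 | step 6 | (3R,4R)-3,4-bis[(tert-butyldimethylsilyl)oxy]-2,6,6-trimethylcyclohexan-1-one hydrazone (C2 epimer mixture) | NN=C1C(C)[C@@H](O[Si](C)(C)C(C)(C)C)[C@H](O[Si](C)(C)C(C)(C)C)CC1(C)C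
F4 | step 6 | (3R,4R)-3,4-bis[(tert-butyldimethylsilyl)oxy]-1-iodo-2,6,6-trimethylcyclohex-1-ene | IC1=C(C)[C@@H](O[Si](C)(C)C(C)(C)C)[C@H](O[Si](C)(C)C(C)(C)C)CC1(C)C
F5 | step 9 | (3E,5E,7E,9E,11E,13E,15E,17E,19E)-3,7,12,16,20,24-hexamethylpentacosa-3,5,7,9,11,13,15,17,19,23-decaen-1-yne | CC(C)=CCC/C(C)=C/C=C/C(C)=C/C=C/C(C)=C/C=C/C=C(C)/C=C/C=C(C)/C#C
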